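**Plan**

- Numbering: ring A is the monophenol ring, counted from its C–OH carbon (position 1) so that the ether carbon is position 4; ring B is the hydroquinone ring, counted from its ether carbon (position 1).
- Retrosynthesis: the three phenolic O–H groups go back to methyl ethers, and the only aromatic C–H (position 3 of ring A, beside the ether carbon at position 4) goes back to a C–CO2Me bond.
- Every ring carbon without oxygen carries bromine (positions 2, 5 and 6 of ring A; positions 3, 4 and 6 of ring B) except position 3 of ring A. With that carbon blocked by the ester, all six C–Br bonds can be cut at once and exhaustive bromination becomes regiospecific.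
- The last cut is the diaryl ether C–O bond at position 4 of ring A, giving an ortho-bromobenzoate and 2,5-dimethoxyphenol.
- Forward: both benzene rings are bought intact and no ring is formed. The order is Ullmann etherification, sixfold bromination, ester cleavage, protodecarboxylation, O-demethylation.
- Stereochemistry: the target has no stereocentre, so nothing has to be set or preserved.

Key step: step 2

Remark: in the target, ring A carries OH at position 1, Br at positions 2, 5 and 6, H at position 3 and the ether oxygen at position 4; ring B carries the ether oxygen at position 1, OH at positions 2 and 5 and Br at positions 3, 4 and 6. Compounds 1 and 2 are assumed to be purchasable.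

**Step 1**
Reactants: 1 methyl 2-bromo-5-methoxybenzoate; 2 2,5-dimethoxyphenol
Product: 3 methyl 5-methoxy-2-(2,5-dimethoxyphenoxy)benzoate
Conditions: CuI (10 mol%), N,N-dimethylglycine (30 mol%), Cs2CO3 (2 equiv), dry 1,4-dioxane, 100 °C, nitrogen atmosphere
Reagents that add atoms: none
Why: Ullmann-type copper-catalysed diaryl ether synthesis, in which the caesium phenoxide of 2 displaces bromide from 1 at monovalent copper, the ortho ester speeding the C–Br activation by coordination and electron withdrawal, while the amino acid ligand allows a temperature at which dry carbonate leaves the methyl ester intact.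

**Step 2**
Reactants: 3 methyl 5-methoxy-2-(2,5-dimethoxyphenoxy)benzoate; 4 bromine
Product: 5 methyl 2,4,5-tribromo-3-methoxy-6-(3,4,6-tribromo-2,5-dimethoxyphenoxy)benzoate
Conditions: Br2 (about 12 equiv), FeBr3 (20 mol%), 1,2-dichloroethane, 0 °C → 60 °C, dark, slow nitrogen sweep
Reagents that add atoms: bromine, BrBr
Why: Each of the six C–Br bonds (positions 2, 5 and 6 of ring A, positions 3, 4 and 6 of ring B) forms by electrophilic aromatic substitution, in which bromine polarised by FeBr3 adds to the ring to give an oxygen-stabilised arenium (Wheland) ion that loses a proton as HBr. The closest known reaction type is the exhaustive Lewis-acid-promoted bromination of aryl ethers, as in the tetrabromination of 1,4-dimethoxybenzene and the perbromination of diphenyl ether. No ring is closed and no stereocentre is created, so neither a mode of cyclisation nor a stereocontrol element is involved. The only selectivity required is complete reaction at the six open positions with position 3 of ring A left untouched, and the substrate secures it because that carbon already carries the ester, so that driving the reaction to the end cannot give a regioisomer. Ring B with its three oxygen donors should fill first, then positions 6 and 2 of ring A beside the methoxy group, and last position 5 of ring A, which is activated only by the twisted diaryl ether oxygen and is the reason for the Lewis acid and gentle heating. The blocking group is kept as the methyl ester because a free ortho-aryloxy acid would be open to ipso-bromodecarboxylation, and xanthone formation is excluded since an ester does not acylate under these conditions and both ring B positions ortho to the ether oxygen end up substituted.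

**Step 3**
Reactants: 5 methyl 2,4,5-tribromo-3-methoxy-6-(3,4,6-tribromo-2,5-dimethoxyphenoxy)benzoate
Product: 6 2,4,5-tribromo-3-methoxy-6-(3,4,6-tribromo-2,5-dimethoxyphenoxy)benzoic acid
Conditions: LiI (5 equiv), pyridine, reflux; then aq. HCl
Reagents that add atoms: none
Why: SN2 dealkylation of a hindered methyl ester with lithium iodide in pyridine, in which iodide attacks the unhindered O-methyl carbon (the carbonyl carbon is shielded by its bromine and aryloxy neighbours) and expels the well-stabilised, lithium-coordinated polybromobenzoate, the iodomethane being trapped by the solvent as 1-methylpyridinium iodide, whereas the aryl methyl ethers, with poorer phenoxide leaving groups, should react much more slowly.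

**Step 4**
Reactants: 6 2,4,5-tribromo-3-methoxy-6-(3,4,6-tribromo-2,5-dimethoxyphenoxy)benzoic acid
Product: 7 1,3,4-tribromo-2-methoxy-5-(3,4,6-tribromo-2,5-dimethoxyphenoxy)benzene
Conditions: Ag2CO3 (10 mol%), AcOH (5 mol%), DMSO, 120 °C
Reagents that add atoms: none
Why: Silver-catalysed protodecarboxylation of an ortho-substituted benzoic acid, in which the monovalent silver carboxylate loses CO2 to an arylsilver species favoured by the two ortho substituents (bromine and aryloxy twist the carboxylate out of plane and stabilise the developing carbanion character) and is then protonated by acetic acid or further substrate, while C–Br bonds and methyl ethers are inert to this catalyst.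

**Step 5**
Reactants: 7 1,3,4-tribromo-2-methoxy-5-(3,4,6-tribromo-2,5-dimethoxyphenoxy)benzene
Product: 8 2,3,5-tribromo-6-(2,3,5-tribromo-4-hydroxyphenoxy)benzene-1,4-diol (CNP0277646.0)
Conditions: BBr3 (6 equiv), CH2Cl2, −78 °C → rt; then degassed H2O, 0 °C, under argon
Reagents that add atoms: none
Why: Boron tribromide O-demethylation of aryl methyl ethers, in which boron binds each methoxy oxygen and bromide removes the methyl group by SN2 to leave aryloxyboranes that water hydrolyses to the phenols, neither the diaryl ether (no sp3 C–O bond) nor the aryl bromides being touched, and the oxidisable hydroquinone of ring B being unmasked only at this last step.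

**Compound list**
1 | methyl 2-bromo-5-methoxybenzoate | COC(=O)c1cc(OC)ccc1Br | starting material
2 | 2,5-dimethoxyphenol | COc1ccc(OC)c(O)c1 | starting material
3 | methyl 5-methoxy-2-(2,5-dimethoxyphenoxy)benzoate | COC(=O)c1cc(OC)ccc1Oc1cc(OC)ccc1OC | intermediate
4 | bromine | BrBr | starting material
5 | methyl 2,4,5-tribromo-3-methoxy-6-(3,4,6-tribromo-2,5-dimethoxyphenoxy)benzoate | COC(=O)c1c(Br)c(OC)c(Br)c(Br)c1Oc1c(Br)c(OC)c(Br)c(Br)c1OC | intermediate
6 | 2,4,5-tribromo-3-methoxy-6-(3,4,6-tribromo-2,5-dimethoxyphenoxy)benzoic acid | OC(=O)c1c(Br)c(OC)c(Br)c(Br)c1Oc1c(Br)c(OC)c(Br)c(Br)c1OC | intermediate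
7 | 1,3,4-tribromo-2-methoxy-5-(3,4,6-tribromo-2,5-dimethoxyphenoxy)benzene | COc1c(Br)cc(Oc2c(OC)c(Br)c(Br)c(OC)c2Br)c(Br)c1Br | intermediate
8 | 2,3,5-tribromo-6-(2,3,5-tribromo-4-hydroxyphenoxy)benzene-1,4-diol | Oc1c(Br)cc(Oc2c(O)c(Br)c(Br)c(O)c2Br)c(Br)c1Br | target

**Step count:** 5 steps in total; longest linear sequence 5 steps (from 1 or 2 to 8).

**Steps most likely to fail**

Step 2 (key step). The bromination may stall before the last, least activated carbon (position 5 of ring A) is filled. Forcing it may bring ipso attack at oxygen-bearing carbons with oxidative loss of methyl groups from the para-dimethoxy ring B, or HBr-mediated cleavage of the ester followed by bromodecarboxylation at position 3 of ring A. The fallback sets out from 3. Bromine in acetic acid without a Lewis acid (about 50 °C) should stop at the pentabromide methyl 2,4-dibromo-3-methoxy-6-(3,4,6-tribromo-2,5-dimethoxyphenoxy)benzoate F1, whose single remaining C–H (position 5 of ring A) lies between a bromine and the aryloxy oxygen and is therefore acidic. Deprotonative magnesiation with TMPMgCl·LiCl in THF at −20 °C should give [2,4-dibromo-3-methoxy-5-(methoxycarbonyl)-6-(3,4,6-tribromo-2,5-dimethoxyphenoxy)phenyl]magnesium chloride F2, which is not isolated; the doubly ortho-substituted ester is shielded from the amide base. Quenching with 1,2-dibromo-1,1,2,2-tetrachloroethane puts in the sixth bromine, and the sequence comes back to the route at 5.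

Step 3. Iodide may also demethylate the aryl methyl ethers flanked by two bromines, whose phenoxides are good leaving groups, or the ester cleavage may stay incomplete; either would give phenol mixtures unfit for the silver step. The fallback sets out from 5 and replaces dealkylation by a redox detour. i-Bu2AlH in CH2Cl2 (−78 °C to 0 °C) should reduce the ester to [2,4,5-tribromo-3-methoxy-6-(3,4,6-tribromo-2,5-dimethoxyphenoxy)phenyl]methanol F3. Dess–Martin periodinane should oxidise it to 2,4,5-tribromo-3-methoxy-6-(3,4,6-tribromo-2,5-dimethoxyphenoxy)benzaldehyde F4. Pinnick oxidation (NaClO2, NaH2PO4, 2-methyl-2-butene, t-BuOH/H2O) should then give the acid, coming back to the route at 6.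

Step 1. The C–O coupling of this ortho-substituted, electron-rich pair may be slow, so that protodebromination of 1 or hydrolysis of the methyl ester under hot carbonate competes. The fallback sets out from 2 and uses metal-free nucleophilic aromatic substitution. Reaction with commercially available 2-fluoro-5-methoxybenzaldehyde F5 (K2CO3, DMF, 120 °C; the ortho formyl group activates the fluoride) should give 5-methoxy-2-(2,5-dimethoxyphenoxy)benzaldehyde F6. Pinnick oxidation leads to 5-methoxy-2-(2,5-dimethoxyphenoxy)benzoic acid F7, and methylation (MeI, K2CO3, DMF) comes back to the route at 3.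

**Further compounds**
F1 | step 2 | methyl 2,4-dibromo-3-methoxy-6-(3,4,6-tribromo-2,5-dimethoxyphenoxy)benzoate | COC(=O)c1c(Br)c(OC)c(Br)cc1Oc1c(Br)c(OC)c(Br)c(Br)c1OC
F2 | step 2 | [2,4-dibromo-3-methoxy-5-(methoxycarbonyl)-6-(3,4,6-tribromo-2,5-dimethoxyphenoxy)phenyl]magnesium chloride | COC(=O)c1c(Br)c(OC)c(Br)c([Mg]Cl)c1Oc1c(Br)c(OC)c(Br)c(Br)c1OC
F3 | step 3 | [2,4,5-tribromo-3-methoxy-6-(3,4,6-tribromo-2,5-dimethoxyphenoxy)phenyl]methanol | OCc1c(Br)c(OC)c(Br)c(Br)c1Oc1c(Br)c(OC)c(Br)c(Br)c1OC
F4 | step 3 | 2,4,5-tribromo-3-methoxy-6-(3,4,6-tribromo-2,5-dimethoxyphenoxy)benzaldehyde | O=Cc1c(Br)c(OC)c(Br)c(Br)c1Oc1c(Br)c(OC)c(Br)c(Br)c1OC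
F5 | step 1 | 2-fluoro-5-methoxybenzaldehyde | O=Cc1cc(OC)ccc1F
F6 | step 1 | 5-methoxy-2-(2,5-dimethoxyphenoxy)benzaldehyde | O=Cc1cc(OC)ccc1Oc1cc(OC)ccc1OC
F7 | step 1 | 5-methoxy-2-(2,5-dimethoxyphenoxy)benzoic acid | OC(=O)c1cc(OC)ccc1Oc1cc(OC)ccc1OC
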